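The data stem from a simulated flask with constants of no real substance, noise included.

How much free catalyst is left when 30% of the starting material is converted is the question of this flask.

| flask | starting material | partner | free catalyst | remark |
|---|---|---|---|---|
| south-west | 1 M | 0.90 M | 10 mM | run made earlier |
| south | 1 M | 1.4 M | 10 mM | run made earlier |
| west | 1 M | 1.8 M | 20 mM | run made earlier |
| flask | 1.0 M | 1.80 M | 10 mM |  |

| south-west: time / min | south-west: target / % | south: time / min | south: target / % | west: time / min | west: target / % |
|---|---|---|---|---|---|
| 2.50 | 3.5 | 2.50 | 5.7 | 2.50 | 13.4 |
| 8.00 | 10.8 | 8.00 | 14.8 | 8.00 | 36.2 |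
| 15.0 | 17.9 | 15.0 | 26.2 | 15.0 | 55.9 |
| 20.0 | 22.7 | 20.0 | 33.3 | 20.0 | 64.4 |
| 30.0 | 30.5 | 30.0 | 43.6 | 30.0 | 78.0 |

(scatter of a reading: 0.5 percentage points)

1. factor on the rate of making target when 30% of the starting material are converted if free catalyst is charged twice over
2. factor on the rate when 30% of the starting material are converted if free catalyst is charged at 2.0 mM instead



Let k be the apparent constant in rate = k[starting material][partner], taken from the integrated form of that law. At 10 mM, the south and south-west readings at 30.0 min give 0.0166 M⁻¹ min⁻¹ and 0.0167 M⁻¹ min⁻¹, so k does not follow the partner charge, and I use it for 1.80 M as well. The west run is this flask with the catalyst doubled. Its reading at 8.00 min, 36.2% converted, lies between the south-west 30.5% and the south 43.6% and gives 0.0351 M⁻¹ min⁻¹. The ratio of this k to the mean of the other two is r = 2.11, more than the factor two of a plain first order in catalyst.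

Two views read this r. The first says the rate follows a power of the catalyst charge, with an order a little above one, and on this r it gives 0.177 at 2.0 mM. The second, mine, says deactivation takes a fixed amount of catalyst at a given conversion, whatever the charge, so k, an average from the start, follows the charge minus the mean loss so far. Then that mean loss is 0.997 mM. Going round once more, a loss growing in step with conversion ends at roughly twice its mean, and scaling from 36.2% back gives L = 1.65 mM, the catalyst lost by 30% conversion, a rough reading given the scatter. My factor at 2.0 mM is 0.0416.

The forecast keeps both views open, “so I can't distinguish them”, and gives 2.25 and 0.1, higher at 2.0 mM than my factor.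

The simulation gives 2.18 and 0.0526, from this scheme:

    starting material + partner + free catalyst → target + free catalyst, rate k1*[starting material]*[partner]*[free catalyst]/(1 + ([starting material]/sat1)) (0.830 M, k = 3.60 M⁻² min⁻¹)
    partner + free catalyst → spent catalyst (k = 0.00780 M⁻¹ min⁻¹)

The power view holds for the doubling, 2.25 against 2.18, where L is 16.5% of the smaller charge, but at 2.0 mM the forecast stands above the flask. In this flask partner goes to target 210 times as fast as to spent catalyst at the start and 150 times as fast after 25.0 min, which prices 30% conversion at 1.43 mM to 2.00 mM of catalyst, and the spent catalyst there is 1.56 mM. In the 2.0 mM flask, L leaves a free share of 17.5%, and the simulated share at that conversion is 22.2%.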